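## Retrosynthetic overview

1. Ring locants: C1 = C(OH)(CH2OH), C2 = CH(OH), C3 = CH(OBz), C4=C5, C6 = CH(OBz). Target 9 ⇐ desilylation of 8 ⇐ trans opening at C3 by benzoate of oxirane 7 (C2–C3, cis to the C1–OH) ⇐ hydroxyl-directed epoxidation of dienol 6.
2. 6 ⇐ rhodium-catalysed allylic (SN2′) opening by benzoate of the temporary C4–O bond of the mirror-symmetric 7-oxanorbornadiene 5. Benzoate enters at C6 trans to the bridge oxygen, which stays as the C1–OH; the choice between the two enantiotopic alkenes sets the absolute configuration.
3. 5 ⇐ Diels–Alder reaction of silylated furfuryl alcohol 2 (supplies C1, C6, C5, C4, the C1 oxygen and CH2OH) with the acetylene equivalent 3 (supplies C2, C3). It forms C1–C2 and C3–C4 and dearomatises the furan.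
4. Enabling feature: the oxygen-bearing quaternary carbon C1 and the alkene carbon C4 are 1,4-related across the six-membered ring, with C4=C5 next to C4. The carbocycle is therefore a 7-oxabicyclo[2.2.1]heptadiene (furan + two carbons) whose C4–O bond has been displaced allylically; the C1 hydroxymethyl is the CH2OH of furfuryl alcohol.
5. Ring order: carbocycle and oxygen bridge together (step 2); bridge opened (step 4); a transient oxirane made and opened (steps 5 and 6).

Key step: step 2

Assumption: adduct 4 is carried as its mixture of racemic endo/exo stereoisomers (all converge to achiral 5), and the ligand antipode needed in step 4 is fixed in a first run, because the sense of induction on this substrate can only be inferred by analogy.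

## Route

Step 1
Reactants: 1 furfuryl alcohol
Product: 2 tert-butyl(furan-2-ylmethoxy)diphenylsilane
Conditions: TBDPSCl, imidazole, DMF, 0 °C → rt
Reagents that add atoms: tert-butyl(chloro)diphenylsilane, CC(C)(C)[Si](Cl)(c1ccccc1)c1ccccc1
Why: Imidazole-promoted silyl ether formation on the primary alcohol; the bulky silyl group should survive every later step, keep the oxabicycles non-volatile and shield the substituted bridgehead in step 4, and no stereocentre is formed.

Step 2
Reactants: 2 tert-butyl(furan-2-ylmethoxy)diphenylsilane; 3 (Z)-1,2-bis(phenylsulfonyl)ethene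
Product: 4 rac-1-[(tert-butyldiphenylsilyloxy)methyl]-5,6-bis(phenylsulfonyl)-7-oxabicyclo[2.2.1]hept-2-ene (sulfonyl groups cis; endo/exo mixture)
Conditions: CH2Cl2 (2 M), rt, 3–5 d, dark
Reagents that add atoms: none
Why: Normal-electron-demand Diels–Alder reaction in which the electron-rich 2-alkylfuran adds suprafacially to the doubly sulfonyl-activated ethene, used here as an acetylene equivalent; the closest known reaction type is the cycloaddition of furan itself with bis(phenylsulfonyl)ethenes followed by reductive desulfonylation. The six-membered carbocycle is closed by this intermolecular [4+2] cycloaddition through the two new σ-bonds C1–C2 and C3–C4, and the two oxolane rings that share the former furan oxygen arise in the same event as the bridged bicycle. The four new stereocentres (bridgeheads C1 and C4, sulfonyl carbons C2 and C3) are controlled only in that the Z-alkene imposes the cis relation of the sulfonyl groups, which is harmless because all four vanish in step 3. The step therefore needs reactivity but no regio- or stereoselectivity: the constitutionally symmetric dienophile removes the regiochemical question that any other two-carbon partner would raise with a 2-substituted furan, and endo and exo adducts converge. The reversibility typical of furan cycloadditions is countered by working at room temperature and high concentration, where the sulfone adduct should be kinetically stable.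

Step 3
Reactants: 4 rac-bis-sulfone adduct
Product: 5 1-[(tert-butyldiphenylsilyloxy)methyl]-7-oxabicyclo[2.2.1]hepta-2,5-diene (achiral)
Conditions: Na(Hg) (6%), NaH2PO4, MeOH/THF, −20 °C
Reagents that add atoms: none
Why: Julia-type reductive elimination of a vicinal bis-sulfone by electron transfer from sodium amalgam under buffered, cold conditions should unmask the second alkene; it is stereoconvergent and leaves a diene with a mirror plane through C1, C4 and the bridging oxygen.

Step 4
Reactants: 5 1-[(tert-butyldiphenylsilyloxy)methyl]-7-oxabicyclo[2.2.1]hepta-2,5-diene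
Product: 6 (1R,6S)-6-(benzoyloxy)-1-[(tert-butyldiphenylsilyloxy)methyl]cyclohexa-2,4-dien-1-ol (OH and OBz trans)
Conditions: [Rh(cod)Cl]2 (2.5 mol%), (S,R)-PPF-PtBu2 (6 mol%), Bu4NI (10 mol%), PhCO2H, Et3N, THF, 60 °C
Reagents that add atoms: benzoic acid, O=C(O)c1ccccc1
Why: Proposed new method: rhodium-catalysed asymmetric ring-opening (SN2′) of an oxabicyclic alkene in which the chiral monovalent-rhodium iodide complex of the ferrocenyl diphosphine (S)-1-[(R)-2-(diphenylphosphino)ferrocenyl]ethyldi-tert-butylphosphine binds the exo face of one alkene and the bridge oxygen, inserts with retention into the doubly allylic C4–O bond at the unsubstituted bridgehead (the C1–O bond being shielded by the CH2OSi group) to give a trivalent-rhodium π-allyl alkoxide, and benzoate then attacks the allyl terminus C6 anti to rhodium, so that the benzoate lies trans to the retained C1–OH and the ligand's choice between the two enantiotopic alkenes sets C1 and C6 together; the closest known reaction type is the rhodium-catalysed asymmetric ring-opening of oxabenzonorbornadienes with carboxylate nucleophiles, where enantiotopic C–O bonds of a meso substrate, not enantiotopic alkenes of a diene, are differentiated.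

Step 5
Reactants: 6 (1R,6S)-dienol benzoate
Product: 7 (1R,2S,3S,6S)-6-(benzoyloxy)-2,3-epoxy-1-[(tert-butyldiphenylsilyloxy)methyl]cyclohex-4-en-1-ol (oxirane cis to the C1–OH, trans to the C6 benzoate)
Conditions: VO(acac)2 (5 mol%), t-BuOOH, CH2Cl2, 0 °C
Reagents that add atoms: tert-butyl hydroperoxide, CC(C)(C)OO
Why: Vanadium-catalysed hydroxyl-directed epoxidation, in which the tertiary C1 alkoxide binds the vanadium peroxide and delivers oxygen only to the adjacent C2=C3 alkene on the face of the C1–OH, which sets C2 and C3 and leaves the C4=C5 alkene next to the benzoate untouched.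

Step 6
Reactants: 7 epoxy alcohol
Product: 8 (1S,2S,3R,6S)-1-[(tert-butyldiphenylsilyloxy)methyl]-1,2-dihydroxycyclohex-4-ene-3,6-diyl dibenzoate
Conditions: Ti(OiPr)4, PhCO2H, CH2Cl2, 0 °C → rt
Reagents that add atoms: benzoic acid, O=C(O)c1ccccc1
Why: Titanium-mediated regioselective opening of a 2,3-epoxy alcohol by a carboxylic acid, in which the C1-alkoxide/oxirane chelate directs benzoate to C3 (also the allylic terminus) with SN2 inversion, so that the C3 benzoate ends trans to the C2 hydroxyl and cis to the C6 benzoate.

Step 7
Reactants: 8 silyl-protected dibenzoate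
Product: 9 (1S,2S,3R,6S)-1,2-dihydroxy-1-(hydroxymethyl)cyclohex-4-ene-3,6-diyl dibenzoate (CNP0212417.1)
Conditions: HF·pyridine, THF/pyridine, 0 °C → rt
Reagents that add atoms: none
Why: Fluoride-mediated silyl ether cleavage under acidic, non-basic conditions, chosen so that neither benzoate should migrate to the neighbouring free hydroxyls; no stereocentre is touched.

## Compound list

1 | furfuryl alcohol (furan-2-ylmethanol) | OCc1ccco1 | starting material
2 | tert-butyl(furan-2-ylmethoxy)diphenylsilane | CC(C)(C)[Si](OCc1ccco1)(c1ccccc1)c1ccccc1 | intermediate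
3 | (Z)-1,2-bis(phenylsulfonyl)ethene | O=S(=O)(/C=C\S(=O)(=O)c1ccccc1)c1ccccc1 | starting material
4 | rac-1-[(tert-butyldiphenylsilyloxy)methyl]-5,6-bis(phenylsulfonyl)-7-oxabicyclo[2.2.1]hept-2-ene, sulfonyl groups cis (exo,exo isomer, one enantiomer drawn; the endo,endo isomer is carried along) | CC(C)(C)[Si](OC[C@]12C=C[C@H](O1)[C@@H]([C@@H]2S(=O)(=O)c1ccccc1)S(=O)(=O)c1ccccc1)(c1ccccc1)c1ccccc1 | intermediate
5 | 1-[(tert-butyldiphenylsilyloxy)methyl]-7-oxabicyclo[2.2.1]hepta-2,5-diene (achiral) | CC(C)(C)[Si](OCC12C=CC(C=C1)O2)(c1ccccc1)c1ccccc1 | intermediate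
6 | (1R,6S)-6-(benzoyloxy)-1-[(tert-butyldiphenylsilyloxy)methyl]cyclohexa-2,4-dien-1-ol (OH and OBz trans) | O=C(O[C@H]1C=CC=C[C@@]1(O)CO[Si](c1ccccc1)(c1ccccc1)C(C)(C)C)c1ccccc1 | intermediate
7 | (1R,2S,3S,6S)-6-(benzoyloxy)-2,3-epoxy-1-[(tert-butyldiphenylsilyloxy)methyl]cyclohex-4-en-1-ol (oxirane cis to 1-OH, trans to 6-OBz) | O=C(O[C@H]1C=C[C@@H]2O[C@@H]2[C@@]1(O)CO[Si](c1ccccc1)(c1ccccc1)C(C)(C)C)c1ccccc1 | intermediate
8 | (1S,2S,3R,6S)-1-[(tert-butyldiphenylsilyloxy)methyl]-1,2-dihydroxycyclohex-4-ene-3,6-diyl dibenzoate | O=C(O[C@H]1C=C[C@@H](OC(=O)c2ccccc2)[C@H](O)[C@@]1(O)CO[Si](c1ccccc1)(c1ccccc1)C(C)(C)C)c1ccccc1 | intermediate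
9 | (1S,2S,3R,6S)-1,2-dihydroxy-1-(hydroxymethyl)cyclohex-4-ene-3,6-diyl dibenzoate (CNP0212417.1) | O=C(O[C@H]1C=C[C@@H](OC(=O)c2ccccc2)[C@H](O)[C@@]1(O)CO)c1ccccc1 | target

## Step count and risks

Total step count: 7. Longest linear sequence: 7 steps (1 → 9); the dienophile 3 is commercial.

Steps most likely to fail:

**Step 4 (Proposed new method).** Three processes may defeat it. The catalyst may discriminate poorly between the two enantiotopic alkenes. Rhodium may insert into the C–O bond at the substituted bridgehead, which would place the benzoate next to C4 in a constitutional isomer. The strained diene may isomerise to a phenol before the nucleophile is captured. The fallback uses known chemistry, sets out from 5 and comes back at 7. Exo-selective mono-epoxidation of one of the two equivalent strained alkenes with mCPBA (CH2Cl2, NaHCO3, 0 °C) should give the racemic exo-epoxide 1-[(tert-butyldiphenylsilyloxy)methyl]-3,8-dioxatricyclo[3.2.1.0^2,4]oct-6-ene F1, whose oxirane already lies cis to the bridge oxygen. F1 is a 7-oxabicyclo[2.2.1]hept-2-ene with a single alkene and a substituted saturated bridge. On such substrates the rhodium-catalysed opening by heteroatom nucleophiles and the catalyst-controlled resolution of bridgehead-substituted oxabicycles are documented. Opening F1 with benzoate under the step-4 catalyst, run as such a resolution, should convert one enantiomer directly into 7 and the other into a separable regioisomer. The route continues at step 6, and step 5 is no longer needed.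

**Step 3.** Methoxide formed at the amalgam surface may deprotonate α to a sulfonyl group and expel the oxygen bridge by β-elimination. Over-reduction and acid-triggered isomerisation of the strained diene during work-up are further risks. The fallback sets out from 2 and comes back at 5 without any reducing or basic step. Diels–Alder reaction of 2 with maleic anhydride (Et2O, rt) should give the racemic exo adduct 1-[(tert-butyldiphenylsilyloxy)methyl]-7-oxabicyclo[2.2.1]hept-5-ene-2,3-dicarboxylic anhydride F2. Hydrolysis (water/THF, rt) gives the corresponding exo,exo-2,3-dicarboxylic acid F3. Oxidative bis-decarboxylation of F3 with Pb(OAc)4 in pyridine under O2 (or anodically, Kolbe-type) should then give diene 5.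

**Step 6.** Benzoate may attack C5 with allylic shift (SN2′). The vinyl oxirane may ionise to an allyl cation and lose stereochemical integrity. The new benzoate may migrate to the C2 hydroxyl under titanium catalysis. The fallback sets out from 6, replaces steps 5 and 6, and comes back at 8. Hydrogen-bond-directed dihydroxylation of the C2=C3 alkene with OsO4·TMEDA (CH2Cl2, −78 °C, then aqueous Na2SO3) should give the all-cis triol (1S,2S,3S,6S)-6-(benzoyloxy)-1-[(tert-butyldiphenylsilyloxy)methyl]cyclohex-4-ene-1,2,3-triol F4. A Mitsunobu reaction (PPh3, DIAD, PhCO2H, THF, 0 °C) at the allylic C3–OH, the only unhindered secondary alcohol, should then install the benzoate with inversion and give 8.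

## Further compounds

F1 | step 4 | rac-1-[(tert-butyldiphenylsilyloxy)methyl]-3,8-dioxatricyclo[3.2.1.0^2,4]oct-6-ene (exo-oxirane, cis to the oxygen bridge; the enantiomer that leads to 7 is drawn) | CC(C)(C)[Si](OC[C@]12C=C[C@H](O1)[C@@H]3O[C@H]23)(c1ccccc1)c1ccccc1
F2 | step 3 | rac-exo-1-[(tert-butyldiphenylsilyloxy)methyl]-7-oxabicyclo[2.2.1]hept-5-ene-2,3-dicarboxylic anhydride (one enantiomer drawn) | CC(C)(C)[Si](OC[C@]12C=C[C@H](O1)[C@@H]3C(=O)OC(=O)[C@H]23)(c1ccccc1)c1ccccc1
F3 | step 3 | rac-exo,exo-1-[(tert-butyldiphenylsilyloxy)methyl]-7-oxabicyclo[2.2.1]hept-5-ene-2,3-dicarboxylic acid (one enantiomer drawn) | CC(C)(C)[Si](OC[C@]12C=C[C@H](O1)[C@H](C(=O)O)[C@@H]2C(=O)O)(c1ccccc1)c1ccccc1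
F4 | step 6 | (1S,2S,3S,6S)-6-(benzoyloxy)-1-[(tert-butyldiphenylsilyloxy)methyl]cyclohex-4-ene-1,2,3-triol (three hydroxyls cis, benzoate trans to them) | O=C(O[C@H]1C=C[C@H](O)[C@H](O)[C@@]1(O)CO[Si](c1ccccc1)(c1ccccc1)C(C)(C)C)c1ccccc1
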